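## The problem

Compound 19 is a flavonol: a 4H-chromen-4-one (ring A fused to the pyranone ring C) with a 4-methoxyphenyl ring B on C2, free hydroxyls on C3 and C5, and a 3-methylbut-2-enyl (prenyl) ether on C7. It has no stereocentre, so the task is one of regiochemistry and of telling oxygens apart. Ring A is a phloroglucinol unit whose three oxygens must end up different: O1 in the heterocycle, O5 as a chelated free phenol, O7 as the prenyl ether. The acyl carbon C4 must sit on C4a, the ring carbon between C8a–O1 and C5–O. The prenyl ether is the fragile group: electrophilic oxidants attack its alkene, acid and hydrogenolysis cleave it, and heat can trigger a Claisen shift, so it should go on last. The 3-hydroxyl cannot be carried on an alkyne carbon and must be added by oxidation of C2=C3 once ring C exists and before the prenyl alkene is present. The enabling feature is that O1 (on C8a) and C4 (on C4a) are on adjacent carbons of ring A, with C4a next to the C5 oxygen. This is the pattern a 3-alkoxybenzyne gives on inserting into the O–C(=O) bond of a carboxylic acid, and the remaining atoms C4–C3–C2–aryl are those of 3-(4-methoxyphenyl)propiolic acid 11.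

## Retrosynthesis

**19 ⇒ 17 + 18.** The last bond made is O7–CH2 of the prenyl ether, which cuts 19 to kaempferide 17 and prenyl bromide 18. Late prenylation keeps the alkene and the allylic C–O bond away from the oxidant that installs O3, from the acid that removes the phenol protecting groups, and from the hot aryne step. Carrying the ether from the start would expose it to all three. The price is a choice among three hydroxyls. The structure supplies it: 7-OH is a vinylogous acid through ring A to C4=O and is the most acidic, while 5-OH and 3-OH are both hydrogen-bonded to the carbonyl oxygen. One equivalent of weak base and of 18 should therefore alkylate O7.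

**17 ⇒ 16 ⇒ 14.** Kaempferide 17 is traced to its 5,7-bis(methoxymethyl) ether 16 (two acetal O–CH2 bonds), and 16 to flavone 14 by removing O3 (the C3–O bond). C2=C3 of 14 is an enol-ether-type double bond and the only alkene present at that stage, which suits a neutral electrophilic oxygen-transfer reagent. MOM ethers are preferred to benzyl ethers because they assist the metalation that makes the aryne precursor and carry no benzylic C–H open to base or oxidant. They are preferred to methyl ethers because those could not be cleaved without touching the 4'-methoxy group. The forward steps must oxidise C2=C3 without attacking the electron-rich ring A, then remove both acetals with acid that 17 tolerates.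

**14 ⇒ 10 + 11 (key disconnection).** Ring C of 14 is opened at O1–C2 to ynone 13, and 13 is cut at C4a–C4 and C8a–O1. These two bonds sit on adjacent ring carbons, so ring A becomes aryne 12, generated from silyl triflate 10, and the partner is the purchased acid 11. The classical cuts (acylating a phloroglucinol ether, then building the chain by aldol or Baker–Venkataraman chemistry) rely on electrophilic substitution of a ring whose free positions are nearly alike. Here three bonds of ring C form in one flask, and the placement of C4 between O1 and O5 follows from the 3-alkoxy group of the aryne. The forward reaction must deliver the carboxylate oxygen to the aryne carbon remote from the OMOM group, transfer the acyl group to the neighbouring carbanion, and close ring C in the 6-endo mode.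

**10 ⇒ 8 ⇒ 4 ⇒ 3 ⇒ 1 + 2.** Silyl triflate 10 is cut at the O–S bond to silyl phenol 9, which is handled only as its carbamate 8. Cutting the C2–Si bond of 8 gives carbamate 4. The carbamate is the strongest ortho-directing group on the ring and cooperates with the adjacent OMOM group, so metalation should occur between them, at the carbon that later becomes C4a. The carbamate is also the latent triflate oxygen, which becomes O1. Carbamate 4 comes from phenol 3, and 3 from phloroglucinol 1 and two equivalents of chloromethyl methyl ether 2 by two O-alkylations. The first step is statistical; after it every step is regiodefined.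

## Roads not taken

**Alternative 1:** The cut is the C2=C3 bond of ring C. Keto ylide A1 carries the 3-oxygen as a 2-(trimethylsilyl)ethyl ether on the ylide carbon and has the ortho oxygen acylated as the 4-methoxybenzoate. On heating, the ylide carbon attacks the ester carbonyl and triphenylphosphine oxide is lost, giving chromone A2.
- Merits: O3 arrives in place, so no oxidation is needed. O5 and O7 are differentiated from the start, so the prenyl ether is carried through and no selective alkylation is required at the end. On this point the alternative is better than the chosen plan, which relies on the acidity gap between 7-OH and 3-OH in its last step.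
- Weak points: a stabilised keto ylide attacking an ester carbonyl is a sluggish Wittig reaction that needs prolonged heating, at which an aryl prenyl ether can undergo Claisen rearrangement. A1 must be assembled linearly (three phenol oxygens differentiated, α-oxygenation, phosphonium salt formation, O-aroylation), so there is little convergence. A2 still needs its silylethyl and MOM groups removed by fluoride and acid in the presence of the acid-sensitive prenyl ether.
- Comparison: the chosen plan answers with a two-component union that makes three ring-C bonds at once and never exposes the prenyl group to heat, acid or oxidant.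

**Alternative 2:** The cut is through ring A at C4a–C5 and C8–C8a. Bromopyranone A3, which already holds ring C, ring B and a 3-pivalate, would react with ketene-acetal diene A4. Loss of HBr, methanol and silanol would aromatise ring A to A5.
- Merits: the full oxygen pattern arrives differentiated (5-OH free, 7-O-prenyl, 3-O-acyl), and A5 is one deacylation from 19. That is fewer steps after the key step than the three of the chosen plan.
- Weak points: a 4-pyranone is a vinylogous ester with aromatic character and a poor dienophile, made poorer by the 2-aryl and 3-acyloxy groups. A3 needs its own multistep synthesis. A4 is hydrolytically labile, and its prenyloxy-substituted diene carbon makes it an allyl vinyl ether, so a [3,3] shift can compete with cycloaddition on warming. Regiochemistry rests on the bromine alone.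
- Comparison: the chosen plan uses an established reaction type for its key step and stable, storable precursors, at the cost of a longer end game.

**Alternative 3:** The cuts are C4a–C4, C4–C3 and O1–C2, with carbon monoxide as C4. Iodophenol A6, CO and 4-ethynylanisole A7 would be joined by zerovalent palladium (from PdCl2(PPh3)2) in Et2NH to an ortho-hydroxyaryl ynone, which closes to flavone A8.
- Merits: this is a widely used flavone synthesis from three simple components. A6 is closer to commercial material than silyl triflate 10, which takes four steps. The benzyl ethers of A8 come off by neutral hydrogenolysis to reach 17 after the same C3 oxidation.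
- Weak points: A6 requires mono-iodination of a phloroglucinol diether whose three free positions are similarly activated. The iodide is flanked by two ortho oxygens and is very electron-rich, so oxidative addition and CO insertion are slow, and direct alkyne coupling without CO can intervene. CO handling is needed. The end game is no shorter.
- Comparison: both routes pass through the same type of ynone and share the risk of 5-exo closure. The alternative reaches its ring-A precursor in fewer steps. The chosen plan sets against that a metal-free, CO-free coupling and a precursor whose substitution is fixed by directed metalation and not by electrophilic halogenation.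

Key step: step 5

Remark: 19 has no stereocentre. The only stereogenic intermediate, epoxide 15, forms as a racemate with a necessarily cis-fused oxirane and is drawn as one enantiomer.

## Route

Step 1
Reactants: 1 phloroglucinol; 2 chloromethyl methyl ether
Product: 3 3,5-bis(methoxymethoxy)phenol
Conditions: MOMCl (2.1 equiv), i-Pr2NEt, DMF, 0 °C to rt; chromatography
Reagents that add atoms: chloromethyl methyl ether (the second equivalent of 2), COCCl
Why: Two successive Williamson-type O-alkylations of the phenoxide with the reactive α-chloro ether, one equivalent of 2 for each methoxymethyl group; the three hydroxyls are equivalent, so the step is statistical, the bis-ether is separated from mono- and tris-ethers, and the mono-ether can be resubmitted.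

Step 2
Reactants: 3 3,5-bis(methoxymethoxy)phenol
Product: 4 3,5-bis(methoxymethoxy)phenyl N-(propan-2-yl)carbamate
Conditions: i-PrNCO, Et3N (cat.), CH2Cl2, rt
Reagents that add atoms: isopropyl isocyanate, CC(C)N=C=O
Why: Base-catalysed addition of the phenol to the isocyanate (carbamoylation); the secondary carbamate is chosen because it directs metalation once N-silylated and can later be cleaved under mild basic conditions.

Step 3
Reactants: 4 3,5-bis(methoxymethoxy)phenyl N-(propan-2-yl)carbamate
Product: 8 3,5-bis(methoxymethoxy)-2-(trimethylsilyl)phenyl N-(propan-2-yl)carbamate, via N-silyl carbamate 5 (not isolated), via aryllithium 6 (not isolated), via bis-silyl carbamate 7 (not isolated)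
Conditions: TBSOTf, TMEDA, Et2O, 0 °C to rt; n-BuLi, TMEDA, −78 °C; TMSCl, −78 °C to rt; sat. aq NH4Cl
Reagents that add atoms: chlorotrimethylsilane, C[Si](C)(C)Cl
Why: Directed ortho-metalation (Snieckus type) after in situ N-silylation; the N-silyl carbamate is the strongest directing group and acts together with the adjacent OMOM group, so deprotonation should occur at the carbon between them (C2 and C6 are equivalent) and not at C4 between the two OMOM groups; TMSCl traps the aryllithium and the N–Si bond hydrolyses on the mildly acidic work-up, chosen to spare the electron-rich aryl–silicon bond.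

Step 4
Reactants: 8 3,5-bis(methoxymethoxy)-2-(trimethylsilyl)phenyl N-(propan-2-yl)carbamate
Product: 10 3,5-bis(methoxymethoxy)-2-(trimethylsilyl)phenyl trifluoromethanesulfonate, via silyl phenol 9 (not isolated)
Conditions: DBU, Et2NH, MeCN, 40 °C; then PhNTf2, rt
Reagents that add atoms: N-phenylbis(trifluoromethanesulfonimide), O=S(=O)(N(c1ccccc1)S(=O)(=O)C(F)(F)F)C(F)(F)F
Why: DBU removes the carbamate N–H and the phenoxide is expelled (E1cB), the isocyanate being trapped by Et2NH as a urea; the phenoxide is triflated in the same flask, so the protodesilylation-prone silyl phenol is never isolated.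

Step 5
Reactants: 10 3,5-bis(methoxymethoxy)-2-(trimethylsilyl)phenyl trifluoromethanesulfonate; 11 3-(4-methoxyphenyl)propiolic acid
Product: 14 5,7-bis(methoxymethoxy)-2-(4-methoxyphenyl)-4H-chromen-4-one, via aryne 12 (not isolated), via hydroxyaryl ynone 13 (not isolated)
Conditions: CsF (excess), THF, 125 °C, sealed tube
Reagents that add atoms: none
Why: Fluoride attacks silicon in 10 and triflate leaves, giving aryne 12. The cesium carboxylate of 11 adds through oxygen to the aryne carbon that carried the triflate, the one remote from the flanking OMOM group, because that inductively withdrawing substituent distorts the aryne and stabilises the negative charge developing on the carbon next to it. The resulting aryl anion attacks the adjacent ester carbonyl, and the strained four-membered alkoxide opens by C–O cleavage to the phenoxide of ynone 13; the aryne has thus inserted into the O–C(=O) bond, making C8a–O1 and C4a–C4 on adjacent carbons with C4 next to the future C5 oxygen. The phenoxide then adds to the alkyne carbon bearing the anisyl group in a 6-endo-dig oxa-Michael closure (O1–C2), and protonation at C3 completes ring C of 14. The closest known reaction type is the insertion of arynes into carboxylic acids to give ortho-hydroxyaryl ketones, which with arylpropiolic acids runs on to flavones. Two selectivities are needed: the site of carboxylate addition, secured by the 3-alkoxy group of the aryne, and 6-endo over 5-exo closure, favoured by the polarisation of the ynone towards its β-carbon and by the stability of the aromatic 4-pyranone. No stereocentre is formed, and the MOM and methyl ethers are inert to CsF.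

Step 6
Reactants: 14 5,7-bis(methoxymethoxy)-2-(4-methoxyphenyl)-4H-chromen-4-one
Product: 16 3-hydroxy-5,7-bis(methoxymethoxy)-2-(4-methoxyphenyl)-4H-chromen-4-one, via flavone epoxide 15 (not isolated)
Conditions: DMDO, acetone/CH2Cl2, 0 °C to rt; concentrate; p-TsOH (cat.), CH2Cl2, rt
Reagents that add atoms: dimethyldioxirane, CC1(C)OO1
Why: Dioxirane epoxidation of the enol-ether-type C2=C3 bond under neutral conditions, then acid-catalysed opening at C2 (cation stabilised by O1 and the anisyl ring) and loss of H3 gives the 3-hydroxyflavone; the racemic epoxide's two stereocentres vanish on aromatisation, and any partial loss of the 5-MOM group is harmless because step 7 removes both.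

Step 7
Reactants: 16 3-hydroxy-5,7-bis(methoxymethoxy)-2-(4-methoxyphenyl)-4H-chromen-4-one
Product: 17 3,5,7-trihydroxy-2-(4-methoxyphenyl)-4H-chromen-4-one (kaempferide)
Conditions: 3 M aq HCl, MeOH, 60 °C
Reagents that add atoms: none
Why: Acid-catalysed acetal exchange cleaves both methoxymethyl ethers (the peri 5-ether fastest); the flavonol core and the aryl methyl ether are stable to these conditions.

Step 8
Reactants: 17 3,5,7-trihydroxy-2-(4-methoxyphenyl)-4H-chromen-4-one (kaempferide); 18 prenyl bromide (1-bromo-3-methylbut-2-ene)
Product: 19 3,5-dihydroxy-2-(4-methoxyphenyl)-7-(3-methylbut-2-enyloxy)-4H-chromen-4-one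
Conditions: 18 (1.05 equiv), K2CO3 (1.1 equiv), acetone, rt to 40 °C
Reagents that add atoms: none
Why: Williamson etherification at the most acidic hydroxyl; 7-OH is a vinylogous acid conjugated to C4=O, whereas 5-OH and 3-OH are hydrogen-bonded to the carbonyl and less acidic, so limiting base and bromide should give the 7-ether by SN2 at the primary allylic carbon.

## Compound list

1 | phloroglucinol (benzene-1,3,5-triol) | Oc1cc(O)cc(O)c1 | starting material
2 | chloromethyl methyl ether | COCCl | starting material
3 | 3,5-bis(methoxymethoxy)phenol | COCOc1cc(O)cc(OCOC)c1 | intermediate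
4 | 3,5-bis(methoxymethoxy)phenyl N-(propan-2-yl)carbamate | COCOc1cc(OCOC)cc(OC(=O)NC(C)C)c1 | intermediate
5 | 3,5-bis(methoxymethoxy)phenyl N-(tert-butyldimethylsilyl)-N-(propan-2-yl)carbamate | COCOc1cc(OCOC)cc(OC(=O)N(C(C)C)[Si](C)(C)C(C)(C)C)c1 | intermediate (not isolated)
6 | {2-[N-(tert-butyldimethylsilyl)-N-(propan-2-yl)carbamoyloxy]-4,6-bis(methoxymethoxy)phenyl}lithium | COCOc1cc(OCOC)c([Li])c(OC(=O)N(C(C)C)[Si](C)(C)C(C)(C)C)c1 | intermediate (not isolated)
7 | 3,5-bis(methoxymethoxy)-2-(trimethylsilyl)phenyl N-(tert-butyldimethylsilyl)-N-(propan-2-yl)carbamate | COCOc1cc(OCOC)c([Si](C)(C)C)c(OC(=O)N(C(C)C)[Si](C)(C)C(C)(C)C)c1 | intermediate (not isolated)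
8 | 3,5-bis(methoxymethoxy)-2-(trimethylsilyl)phenyl N-(propan-2-yl)carbamate | COCOc1cc(OCOC)c([Si](C)(C)C)c(OC(=O)NC(C)C)c1 | intermediate
9 | 3,5-bis(methoxymethoxy)-2-(trimethylsilyl)phenol | COCOc1cc(O)c([Si](C)(C)C)c(OCOC)c1 | intermediate (not isolated)
10 | 3,5-bis(methoxymethoxy)-2-(trimethylsilyl)phenyl trifluoromethanesulfonate | COCOc1cc(OCOC)cc(OS(=O)(=O)C(F)(F)F)c1[Si](C)(C)C | intermediate
11 | 3-(4-methoxyphenyl)propiolic acid (3-(4-methoxyphenyl)prop-2-ynoic acid) | COc1ccc(C#CC(=O)O)cc1 | starting material
12 | 3,5-bis(methoxymethoxy)benzyne (1,2-didehydro-3,5-bis(methoxymethoxy)benzene) | COCOC1=CC(OCOC)=CC#C1 | intermediate (not isolated)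
13 | 1-[2-hydroxy-4,6-bis(methoxymethoxy)phenyl]-3-(4-methoxyphenyl)prop-2-yn-1-one | COCOc1cc(O)c(C(=O)C#Cc2ccc(OC)cc2)c(OCOC)c1 | intermediate (not isolated)
14 | 5,7-bis(methoxymethoxy)-2-(4-methoxyphenyl)-4H-chromen-4-one | O=c1cc(-c2ccc(OC)cc2)oc2cc(OCOC)cc(OCOC)c12 | intermediate
15 | racemic 2,3-epoxy-5,7-bis(methoxymethoxy)-2-(4-methoxyphenyl)chroman-4-one (cis-fused oxirane, one enantiomer drawn) | O=C1c2c(OCOC)cc(OCOC)cc2O[C@]2(c3ccc(OC)cc3)O[C@H]12 | intermediate (not isolated)
16 | 3-hydroxy-5,7-bis(methoxymethoxy)-2-(4-methoxyphenyl)-4H-chromen-4-one | COCOc1cc(OCOC)c2c(=O)c(O)c(-c3ccc(OC)cc3)oc2c1 | intermediate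
17 | 3,5,7-trihydroxy-2-(4-methoxyphenyl)-4H-chromen-4-one (kaempferide) | COc1ccc(-c2oc3cc(O)cc(O)c3c(=O)c2O)cc1 | intermediate
18 | prenyl bromide (1-bromo-3-methylbut-2-ene) | CC(C)=CCBr | starting material
19 | 3,5-dihydroxy-2-(4-methoxyphenyl)-7-(3-methylbut-2-enyloxy)-4H-chromen-4-one | COc1ccc(-c2oc3cc(OCC=C(C)C)cc(O)c3c(=O)c2O)cc1 | target

## Step count and risk

Total: 8 steps. Longest linear sequence: 8 steps, from phloroglucinol 1 to 19; acid 11 and bromide 18 enter as purchased materials.

**Step 5 (key step).** Four things could go wrong: the propiolate could lose carbon dioxide at 125 °C before it meets the aryne; the aryl anion could be protonated before acyl transfer, stopping at simple O-arylation; the phenoxide of 13 could be arylated by a second aryne or close in the 5-exo mode; or the carboxylate could add at the wrong aryne carbon. The fallback forms C4a–C4 by directed metalation instead of aryne insertion. It sets out from carbamate 4 and acid 11. Acid 11 is converted (amide coupling with N,O-dimethylhydroxylamine) into the Weinreb amide N-methoxy-N-methyl-3-(4-methoxyphenyl)prop-2-ynamide F1. Carbamate 4 is N-silylated and lithiated as in step 3 (through 5 and 6), and 6 is acylated with F1. This gives the N-silyl ynone 3,5-bis(methoxymethoxy)-2-[3-(4-methoxyphenyl)prop-2-ynoyl]phenyl N-(tert-butyldimethylsilyl)-N-(propan-2-yl)carbamate F2, which is hydrolysed on work-up to 3,5-bis(methoxymethoxy)-2-[3-(4-methoxyphenyl)prop-2-ynoyl]phenyl N-(propan-2-yl)carbamate F3. DBU and Et2NH in MeCN then cleave the carbamate as in step 4. The liberated phenoxide of 13 closes through O1–C2, and the sequence rejoins the route at flavone 14.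

**Step 3.** Metalation could occur at C4 between the two OMOM groups; the carbamoyl group could migrate to carbon (anionic Fries shift) if the aryllithium warms; or the electron-rich aryl–silicon bond could be protonated during work-up. The fallback places the silyl group by halogen–metal exchange and sets out from phenol 3. Ortho-selective bromination (NBS, cat. i-Pr2NH, CH2Cl2) gives 2-bromo-3,5-bis(methoxymethoxy)phenol F4. O-Silylation with hexamethyldisilazane gives [2-bromo-3,5-bis(methoxymethoxy)phenoxy]trimethylsilane F5. Treatment with n-BuLi at −78 °C brings about bromine–lithium exchange and 1,3 oxygen-to-carbon silyl migration, giving the lithium salt of 9, which is triflated with Tf2O. The sequence rejoins the route at silyl triflate 10.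

**Step 6.** The dioxirane could oxidise the electron-rich ring A or the acetal C–H bonds in competition with the carbonyl-deactivated C2=C3 bond; conversion could be incomplete; or the epoxide could be diverted by adventitious nucleophiles before rearranging. The fallback introduces O3 by deprotonation, borylation and oxidation and sets out from flavone 14. Lithium diisopropylamide (LiN(i-Pr)2) in THF at −78 °C removes H3 to give [5,7-bis(methoxymethoxy)-2-(4-methoxyphenyl)-4-oxo-4H-chromen-3-yl]lithium F6. B(OMe)3 converts it into dimethyl [5,7-bis(methoxymethoxy)-2-(4-methoxyphenyl)-4-oxo-4H-chromen-3-yl]boronate F7. Oxidation with H2O2 in AcOH rejoins the route at flavonol 16.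

**Step 8.** Alkylation could continue at O3 once the 7-ether has formed, or occur at carbon (C6 or C8) of the ambident phenoxide, because the acidity gap between 7-OH and 3-OH is smaller than that to 5-OH. The fallback masks O3 and sets out from flavonol 16. Benzoylation (BzCl, pyridine) gives 5,7-bis(methoxymethoxy)-2-(4-methoxyphenyl)-4-oxo-4H-chromen-3-yl benzoate F8. HCl in MeOH at rt removes both MOM groups to give 5,7-dihydroxy-2-(4-methoxyphenyl)-4-oxo-4H-chromen-3-yl benzoate F9. Alkylation with 18 and K2CO3 in acetone can then occur only at O7, since 5-OH is chelated, and gives 5-hydroxy-2-(4-methoxyphenyl)-7-(3-methylbut-2-enyloxy)-4-oxo-4H-chromen-3-yl benzoate F10. Methanolysis of the benzoate (K2CO3, MeOH, rt) rejoins the route at target 19.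

## Further compounds

F1 | step 5 | N-methoxy-N-methyl-3-(4-methoxyphenyl)prop-2-ynamide | COc1ccc(C#CC(=O)N(C)OC)cc1
F2 | step 5 | 3,5-bis(methoxymethoxy)-2-[3-(4-methoxyphenyl)prop-2-ynoyl]phenyl N-(tert-butyldimethylsilyl)-N-(propan-2-yl)carbamate | COCOc1cc(OCOC)c(C(=O)C#Cc2ccc(OC)cc2)c(OC(=O)N(C(C)C)[Si](C)(C)C(C)(C)C)c1
F3 | step 5 | 3,5-bis(methoxymethoxy)-2-[3-(4-methoxyphenyl)prop-2-ynoyl]phenyl N-(propan-2-yl)carbamate | COCOc1cc(OCOC)c(C(=O)C#Cc2ccc(OC)cc2)c(OC(=O)NC(C)C)c1
F4 | step 3 | 2-bromo-3,5-bis(methoxymethoxy)phenol | COCOc1cc(O)c(Br)c(OCOC)c1
F5 | step 3 | [2-bromo-3,5-bis(methoxymethoxy)phenoxy]trimethylsilane | COCOc1cc(O[Si](C)(C)C)c(Br)c(OCOC)c1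
F6 | step 6 | [5,7-bis(methoxymethoxy)-2-(4-methoxyphenyl)-4-oxo-4H-chromen-3-yl]lithium | [Li]c1c(-c2ccc(OC)cc2)oc2cc(OCOC)cc(OCOC)c2c1=O
F7 | step 6 | dimethyl [5,7-bis(methoxymethoxy)-2-(4-methoxyphenyl)-4-oxo-4H-chromen-3-yl]boronate | COB(OC)c1c(-c2ccc(OC)cc2)oc2cc(OCOC)cc(OCOC)c2c1=O
F8 | step 8 | 5,7-bis(methoxymethoxy)-2-(4-methoxyphenyl)-4-oxo-4H-chromen-3-yl benzoate | COCOc1cc(OCOC)c2c(=O)c(OC(=O)c3ccccc3)c(-c3ccc(OC)cc3)oc2c1
F9 | step 8 | 5,7-dihydroxy-2-(4-methoxyphenyl)-4-oxo-4H-chromen-3-yl benzoate | COc1ccc(-c2oc3cc(O)cc(O)c3c(=O)c2OC(=O)c2ccccc2)cc1
F10 | step 8 | 5-hydroxy-2-(4-methoxyphenyl)-7-(3-methylbut-2-enyloxy)-4-oxo-4H-chromen-3-yl benzoate | COc1ccc(-c2oc3cc(OCC=C(C)C)cc(O)c3c(=O)c2OC(=O)c2ccccc2)cc1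
A1 | alternative 1 | 3-(methoxymethoxy)-5-(3-methylbut-2-enyloxy)-2-[2-(2-trimethylsilylethoxy)-2-(triphenylphosphoranylidene)acetyl]phenyl 4-methoxybenzoate | COCOc1cc(OCC=C(C)C)cc(OC(=O)c2ccc(OC)cc2)c1C(=O)C(OCC[Si](C)(C)C)=P(c1ccccc1)(c1ccccc1)c1ccccc1
A2 | alternative 1 | 2-(4-methoxyphenyl)-5-(methoxymethoxy)-7-(3-methylbut-2-enyloxy)-3-(2-trimethylsilylethoxy)-4H-chromen-4-one | O=c1c(OCC[Si](C)(C)C)c(-c2ccc(OC)cc2)oc2cc(OCC=C(C)C)cc(OCOC)c12
A3 | alternative 2 | 5-bromo-2-(4-methoxyphenyl)-4-oxo-4H-pyran-3-yl 2,2-dimethylpropanoate | CC(C)(C)C(=O)Oc1c(-c2ccc(OC)cc2)occ(Br)c1=O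
A4 | alternative 2 | trimethyl{[1-methoxy-3-(3-methylbut-2-enyloxy)buta-1,3-dien-1-yl]oxy}silane (E/Z mixture) | COC(O[Si](C)(C)C)=CC(=C)OCC=C(C)C
A5 | alternative 2 | 5-hydroxy-2-(4-methoxyphenyl)-7-(3-methylbut-2-enyloxy)-4-oxo-4H-chromen-3-yl 2,2-dimethylpropanoate | CC(C)(C)C(=O)Oc1c(-c2ccc(OC)cc2)oc2cc(OCC=C(C)C)cc(O)c2c1=O
A6 | alternative 3 | 3,5-bis(benzyloxy)-2-iodophenol | Oc1cc(OCc2ccccc2)cc(OCc2ccccc2)c1I
A7 | alternative 3 | 4-ethynylanisole (1-ethynyl-4-methoxybenzene) | C#Cc1ccc(OC)cc1
A8 | alternative 3 | 5,7-bis(benzyloxy)-2-(4-methoxyphenyl)-4H-chromen-4-one | O=c1cc(-c2ccc(OC)cc2)oc2cc(OCc3ccccc3)cc(OCc3ccccc3)c12
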